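Early in a run I read a ratio of two products as a ratio of two rates at one moment, and that is what I reckoned from when you asked me for a quick number.

- dawn: substrate 33 mM; first nucleophile 39.6 mM; second nucleophile 11 mM; run made earlier
- flask: substrate 22 mM; first nucleophile 39.6 mM; second nucleophile 11.0 mM; time 15 d

dawn run (percent of the substrate charged)

| time / d | target / % | other capture product / % | substrate / % |
|---|---|---|---|
| 0.500 | 20.1 | 22.2 | 3.2 |
| 1.04 | 18.1 | 26.0 | 0.5 |
| 1.67 | 14.1 | 26.7 | 0.9 |
| 2.08 | 13.2 | 26.1 | 0 |
| 2.50 | 10.8 | 25.2 | 0 |
| 3.00 | 9.5 | 25.1 | 0.7 |

(readings scatter by 0.5 percentage points)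

1. ratio of target to other capture product at 1.5 h
2. ratio of target to other capture product at 15 d

In the dawn run the other capture product stopped near 26.7%, which is 8.81 mM against 11 mM of second nucleophile charged, so I took it as the product of the second nucleophile and the target as the product of the first. If both capture one pool, the ratio of their rates goes with c(first nucleophile)/c(second nucleophile). I called this at the charge the charge ratio, 3.60; the early ratio divided by it is the selectivity factor. The new flask has the same charge ratio as the dawn run, and at the start, with both nucleophiles at their charges, the substrate cancels from the ratio, so I read its early ratio from the dawn run.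

There the ratio read 0.905 at 0.500 d and 0.378 at 3.00 d, so its logarithm drifted by 0.349 d⁻¹. Carried back to 1.5 h this gave 1.05, and carried forward to 15 d it gave 0.00575; I took both over for the new flask as estimates, the later one as a rough figure from a run with another substrate charge. The first two readings drifted faster than that, so I held the early figure as low.

Your forecast differed from mine, giving 1.5 and 0.02, with the words “Target decays steadily”.

The flask gave 1.80 at 1.5 h and 0.00345 at 15 d, when it held 0.123% target against 35.7% other capture product.

    substrate → intermediate (k = 0.00470 min⁻¹)
    2 second nucleophile → self-condensation product (k = 0.0560 M⁻¹ min⁻¹)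
    first nucleophile → decomposed reagent (k = 3.10 × 10⁻⁵ min⁻¹)
    intermediate → solvolysis product (k = 3.10 × 10⁻⁴ min⁻¹)
    first nucleophile + intermediate ⇌ target (K = 14.0 M⁻¹, k = 0.120 M⁻¹ min⁻¹)
    second nucleophile + intermediate → other capture product (k = 0.200 M⁻¹ min⁻¹)

Divided by the charge ratio of 3.60, the flask's early ratio makes a selectivity factor of 0.500. Multiplied by the charge ratio of the same flask charged with 160 mM of first nucleophile, that factor gives 7.28, and that flask gave 7.12.

The data are simulated from invented constants, and the scatter is random.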